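## The problem

The target 16 is a fully substituted cyclobutane. C1 and C2 are CH carbons carrying CO2Me and CO2H; C3 (next to C2) and C4 (next to C1) are adjacent quaternary carbons, each carrying a methyl group and C6 of a 4-methoxy-3-methyl-2-pyranone. Both carboxyl groups and both methyl groups lie on one face and both pyranones on the other, so the skeleton has a mirror plane and the molecule is chiral only because one of two enantiotopic carboxyls is a methyl ester. Absolute configuration is therefore a single desymmetrisation, and any later event that lets ester and acid change places (anhydride re-closure, acyl transfer) would racemise the material. C3 and C4 cannot be corrected once made, so their configuration relative to C1/C2 must come from the ring-forming event. C1 and C2 are α to carbonyl groups and cis to everything around them, so prolonged strong base is a threat. The methoxypyranones are vinylogous carbonates that hydroxide or methoxide open; they must be made late, and the last deprotection has to be acidic. The enabling feature is that C3–C4 with its two methyl groups is what remains of a 1,2-dimethylcyclobutene double bond, and the two pyranone C6 atoms, cis to each other and anti to the carboxyls, are the ends of a two-carbon unit that added to that double bond from its open face and was then cut in the middle.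

## Retrosynthesis

**16 from 15.** The free acid at C2 is masked as a tert-butyl ester. Acidolysis is the one ester cleavage that leaves the methyl ester and both pyranones alone. Benzyl would need hydrogenolysis next to two pyranone double bonds, and a second methyl ester would need base. The forward step only has to lose isobutene.

**15 from 9 and two molecules of 10 (through 14, 13 and 12).** Each pyranone is cut at the O-methyl bond, at the lactone O1–C2 bond and at C5–C6. That leaves a formyl group on C3 and on C4 (dialdehyde 9) and the five-carbon keto ester 10. Coupling preformed pyranones to vicinal quaternary carbons has no dependable method. The acid-level version of the same cut needs a cis-1,2-diacid on quaternary carbons to be activated twice, and such diacids collapse to the five-membered anhydride. The aldehydes are non-enolisable and more electrophilic. The precursor is simpler by both heterocycles and twelve carbons. The forward sequence asks for a twofold γ-aldol, an oxidation, a lactonisation and an O-methylation.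

**9 from 7 (through 8).** The two formyl carbons are rejoined by a C–C bond into a cis-cyclobutane-1,2-diol, held as its cyclic carbonate. Two one-carbon stubs on quaternary carbons become one two-carbon bridge, so their cis relationship and their anti relationship to C1/C2 become ring fusion in a bicyclo[2.2.0]hexane. The forward steps are carbonate methanolysis and glycol cleavage; the stereocentres of the bridge are destroyed, so their configuration is immaterial.

**7 from 5 (through 6).** The methyl/tert-butyl ester pair is traced to a meso anhydride, opened by methanol under alkaloid control and then tert-butylated. The desymmetrisation is placed here and not at the end. From 6 onward no step activates either carboxyl, so the ester and acid cannot exchange. A late desymmetrisation would need both esters cleaved and an anhydride closed and opened in the presence of the pyranones, three steps where one now suffices. Precursor 5 is achiral.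

**5 from 3 and 4.** This is the key cut: the two bonds from C3 and C4 to the carbonate carbons. Vinylene carbonate (4) is the two-carbon unit and the dimethylcyclobutene anhydride 3 the acceptor. The neighbouring cut is a [2+2] of maleic anhydride with a tetrasubstituted alkene that already carries both stubs. It would leave head/tail pairing and syn/anti selectivity to a crossed photodimerisation with no rigid element to control them. Here the cis-fused anhydride blocks one face of a flat cyclobutene, and both new bonds must form on the other. The step has to create two adjacent quaternary centres and a strained bicycle, which only a photochemical biradical route delivers readily.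

**3 from 1 and 2.** The cyclobutene is cut at its two single bonds flanking the alkene, back to maleic anhydride (1) and 2-butyne (2). The sensitised [2+2] sets the cis relationship of C1/C2 through the anhydride ring and brings in both methyl groups.

## Roads not taken

**Alternative 1:** Both pyranone C5–C6 bonds are cut at the acid oxidation level. In the forward step the bis(acyl chloride) A2 would be C-acylated twice at the terminal carbon of the bis(trimethylsilyl) dienol ether A3, giving the bis(3,5-dioxo ester) A1.
- Merits: A1 holds every carbon of the target at the oxidation level needed for lactonisation. It is the di-tert-butyl counterpart of 13, so the later steps are shared.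
- Weak points: A2 must come from a cis-1,2-diacid on vicinal quaternary carbons, which chlorinating agents tend to turn into the cyclic anhydride. Both acyl chlorides are neopentyl and crowd each other. O-acylation and attack through the central carbon of A3 compete. The Lewis acid or HCl present endangers the tert-butyl esters.
- Weak points in the end game: the meso di-tert-butyl pattern postpones desymmetrisation, so both esters must be cleaved and an anhydride closed and opened beside two pyranones.
- Comparison: this is a pyranone tactic, not a ring synthesis. Grafted onto the chosen route it would need a chlorite oxidation and an acid chloride formation before the coupling, against one oxidation after the aldol here. It would avoid the lactolate risk of step 7, and that is its real advantage. The chosen plan sets against it an electrophile that comes straight from the glycol cleavage and cannot collapse to an anhydride.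

**Alternative 2:** Both O1–C6 bonds are cut. In the forward step Ph3PAuCl with AgOTf would activate the two ynones of A5 so that each tert-butyl ester carbonyl oxygen attacks the ring-bound alkyne carbon. Both rings close with loss of the tert-butyl groups, giving the bis(hydroxypyranone) A4.
- Merits: the closure is neutral and catalytic, and the regiochemistry of the ring is unambiguous. No 1,4-diketone array is ever exposed to base, so it is gentler than step 9 here.
- Weak points: A5 needs two alkynes on vicinal quaternary carbons, most plausibly from dialdehyde 9 by homologation, followed by acylation with a methylmalonyl unit. That is several steps more than aldol and oxidation. The 6-endo attack has to occur at an alkyne carbon next to a quaternary centre.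
- Weak points in the end game: A4 is a dimethyl ester, so the mono-acid could only be released by base (which the pyranones do not tolerate) or by an enzyme of unknown selectivity.
- Comparison: better at the ring closure itself, longer by two to three steps, worse in the end game, and silent on the cyclobutane.

**Alternative 3:** The cut is the C1–C2 bond of the target ring. In the forward step, irradiation of the dihydrophthalic anhydride A7 would close its diene disrotatorily to the bicyclo[2.2.0]hex-5-ene anhydride A6. Cleavage of the cyclobutene would then leave C1/C2 as formyl groups and C3/C4 as an anhydride.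
- Merits: the photoreaction is unimolecular, so there is no partner, no dimerisation and no cross-selectivity. A6 contains the whole ring with all four stereocentres, as 5 does. In this respect it is better than the intermolecular key step chosen here.
- Weak points: A7 has to be built by a Diels–Alder reaction of a tetrasubstituted, sluggish dienophile and then adjusted to the diene. Under irradiation, 6π ring opening to a triene competes with the 4π closure. The fold of the bicycle (anhydride anti or syn to the cyclobutene) is decided by the diene conformation and not by an obvious steric bias.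
- Weak points in oxidation level: the stubs arrive the wrong way round for pyranone building. C3/C4 come as a neopentyl anhydride (the acylation problem of Alternative 1) and C1/C2 as aldehydes, so a redox shuffle is needed.
- Comparison: the chosen plan sets against the unimolecular photoreaction three commodity starting materials, a rigid convex face for stereocontrol, and stubs that appear at the aldehyde level exactly where the pyranones grow.

Key step: step 2

Assumption: the carbonate ring of 5 is drawn exo (oxygens on the methyl-bearing face of their cyclobutane) and any endo epimer converges with it at 9; the alkaloid in step 3 is assigned from the usual facial model for bicyclic meso anhydrides and the configuration of 6 is to be confirmed by correlation.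

## Route

Step 1
Reactants: 1 maleic anhydride; 2 2-butyne
Product: 3 cis-3,4-dimethylcyclobut-3-ene-1,2-dicarboxylic anhydride (meso)
Conditions: hν (>300 nm, Pyrex), acetophenone (sens.), MeCN, 2 (5 equiv), 0–10 °C
Reagents that add atoms: none
Why: Sensitised [2+2] photocycloaddition of triplet maleic anhydride to the alkyne through a 1,4-biradical; the five-membered anhydride enforces the cis ring fusion (future C1/C2), and excess alkyne limits addition of a second maleic anhydride to the product.

Step 2
Reactants: 3 cis-3,4-dimethylcyclobut-3-ene-1,2-dicarboxylic anhydride; 4 vinylene carbonate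
Product: 5 cis,anti,cis-1,4-dimethylbicyclo[2.2.0]hexane-2,3-diol cyclic carbonate 5,6-dicarboxylic anhydride (meso)
Conditions: hν (ca. 300 nm, quartz), acetone (solvent and sensitiser), 4 (5 equiv), 5–10 °C
Reagents that add atoms: none
Why: Triplet acetone passes its energy to vinylene carbonate, whose ring keeps the triplet from relaxing by twisting; this triplet adds to C3=C4 of 3 to give a 1,4-biradical (tertiary cyclobutyl and dioxolanonyl radicals) that closes after intersystem crossing. The closest known reactions are the acetone-sensitised [2+2] photocycloadditions of vinylene carbonate to alkenes and the sensitised additions of cyclic alkenes such as maleic anhydride to cyclobutenes, which give bicyclo[2.2.0]hexanes. The one ring formed, the carbonate-bearing cyclobutane, closes stepwise by radical recombination and is necessarily cis-fused to both the dioxolanone and the existing cyclobutane, so the bridgehead methyl groups are cis. The two quaternary centres (future C3 and C4) are set by the face of attack: the cis-fused anhydride folds over one face of the flat cyclobutene, so both bonds form on the open face, which places the new carbons trans and the methyl groups cis to the carboxyl carbons. The two carbonate CH centres are set by the orientation of the dioxolanone at closure (exo expected) and are erased in step 6. The step needs facial selectivity, secured by the bicyclic anhydride, and cross- over homo-addition, secured by excess 4 and dilute 3; there is no regiochemical issue because both partners are symmetric.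

Step 3
Reactants: 5 cis,anti,cis-1,4-dimethylbicyclo[2.2.0]hexane-2,3-diol cyclic carbonate 5,6-dicarboxylic anhydride
Product: 6 monomethyl ester of the carbonate diacid (single enantiomer; CO2Me on the future C1, free CO2H on the future C2)
Conditions: quinidine (1.1 equiv), MeOH (3 equiv), toluene, −55 °C; aq. HCl work-up (alkaloid recovered)
Reagents that add atoms: methanol, CO
Why: Alkaloid-mediated enantiotopos-selective methanolysis of a meso succinic-type anhydride (general-base delivery of methanol to one carbonyl); no stereocentre is created, but the choice of carbonyl fixes the absolute configuration of all four ring centres. On the facial model for bicyclic meso anhydrides the quinidine series should place the ester on the future C1, and the cyclic carbonate should be inert to methanol and a tertiary amine at this temperature.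

Step 4
Reactants: 6 monomethyl ester of the carbonate diacid
Product: 7 tert-butyl methyl diester of the carbonate diacid (CO2Me on future C1, CO2t-Bu on future C2)
Conditions: tert-butyl 2,2,2-trichloroacetimidate (2.5 equiv), CH2Cl2/cyclohexane, rt (BF3·OEt2 cat. if slow)
Reagents that add atoms: tert-butyl 2,2,2-trichloroacetimidate, CC(C)(C)OC(=N)C(Cl)(Cl)Cl
Why: Acid-promoted O-alkylation of the carboxylic acid by the imidate (tert-butyl cation transfer); the carboxyl is never turned into an acyl donor, so it cannot close onto the neighbouring ester and the enantiomeric purity of 6 should be carried over.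

Step 5
Reactants: 7 tert-butyl methyl diester of the carbonate diacid
Product: 8 tert-butyl methyl cis-2,3-dihydroxy-1,4-dimethylbicyclo[2.2.0]hexane-5,6-dicarboxylate (ester positions as in 7)
Conditions: K2CO3 (0.2 equiv), MeOH, 0 °C → rt
Reagents that add atoms: none
Why: Base-catalysed transesterification of the strained five-membered carbonate to the cis-diol with release of dimethyl carbonate; in methanol exchange at the methyl ester is degenerate and the tert-butyl ester is too hindered to exchange.

Step 6
Reactants: 8 tert-butyl methyl cis-2,3-dihydroxy-1,4-dimethylbicyclo[2.2.0]hexane-5,6-dicarboxylate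
Product: 9 1-tert-butyl 2-methyl (1S,2R,3S,4R)-3,4-diformyl-3,4-dimethylcyclobutane-1,2-dicarboxylate
Conditions: NaIO4 on silica gel, CH2Cl2, rt
Reagents that add atoms: none
Why: Periodate glycol cleavage through the cyclic periodate ester, favoured for a cis-cyclobutane-1,2-diol because the strain of the bicyclo[2.2.0]hexane is released; the formyl groups stay cis on the quaternary carbons and cannot enolise. The supported reagent keeps water low, so the dialdehyde is expected instead of its cyclic hydrate.

Step 7
Reactants: 9 1-tert-butyl 2-methyl (1S,2R,3S,4R)-3,4-diformyl-3,4-dimethylcyclobutane-1,2-dicarboxylate; 10 methyl 2-methylacetoacetate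
Product: 12 1-tert-butyl 2-methyl (1S,2R,3S,4R)-3,4-bis(1-hydroxy-5-methoxy-4-methyl-3,5-dioxopentyl)-3,4-dimethylcyclobutane-1,2-dicarboxylate, via dilithium dienolate of methyl 2-methylacetoacetate 11 (not isolated)
Conditions: 10 (5 equiv), LiN(i-Pr)2 (10 equiv), THF, 0 °C; then 9, −78 °C; aq. NH4Cl
Reagents that add atoms: none
Why: γ-Selective aldol addition of a β-keto ester dianion to an aldehyde, carried out twice; the terminal carbanion is the more nucleophilic site and aldehydes outpace the ring esters at −78 °C. The new carbinol and α-methyl centres form as mixtures that steps 8 and 9 erase.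

Step 8
Reactants: 12 1-tert-butyl 2-methyl (1S,2R,3S,4R)-3,4-bis(1-hydroxy-5-methoxy-4-methyl-3,5-dioxopentyl)-3,4-dimethylcyclobutane-1,2-dicarboxylate
Product: 13 1-tert-butyl 2-methyl (1S,2R,3S,4R)-3,4-bis(5-methoxy-4-methyl-3,5-dioxopentanoyl)-3,4-dimethylcyclobutane-1,2-dicarboxylate
Conditions: Dess–Martin periodinane (3 equiv), CH2Cl2, 0 °C → rt
Reagents that add atoms: none
Why: Dess–Martin oxidation of the two secondary alcohols to β,δ-diketo esters under neutral, non-aqueous conditions that leave both ring esters and the acidic methine alone.

Step 9
Reactants: 13 1-tert-butyl 2-methyl (1S,2R,3S,4R)-3,4-bis(5-methoxy-4-methyl-3,5-dioxopentanoyl)-3,4-dimethylcyclobutane-1,2-dicarboxylate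
Product: 14 1-tert-butyl 2-methyl (1S,2R,3S,4R)-3,4-bis(4-hydroxy-3-methyl-2-oxo-2H-pyran-6-yl)-3,4-dimethylcyclobutane-1,2-dicarboxylate
Conditions: 1,8-diazabicyclo[5.4.0]undec-7-ene (DBU, 2.5 equiv), toluene, rt → 50 °C; aq. HCl work-up
Reagents that add atoms: none
Why: Base-mediated lactonisation of a 3,5-dioxo ester: the enolate oxygen of the ketone next to the ring attacks the side-chain methyl ester (6-exo-trig) and methanol is lost, giving the 4-hydroxy-2-pyranone, twice. The non-nucleophilic amidine should not touch the ring esters.

Step 10
Reactants: 14 1-tert-butyl 2-methyl (1S,2R,3S,4R)-3,4-bis(4-hydroxy-3-methyl-2-oxo-2H-pyran-6-yl)-3,4-dimethylcyclobutane-1,2-dicarboxylate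
Product: 15 1-tert-butyl 2-methyl (1S,2R,3S,4R)-3,4-bis(4-methoxy-3-methyl-2-oxo-2H-pyran-6-yl)-3,4-dimethylcyclobutane-1,2-dicarboxylate
Conditions: Me2SO4 (3 equiv), K2CO3 (4 equiv), acetone, rt → 40 °C
Reagents that add atoms: dimethyl sulfate, COS(=O)(=O)OC
Why: O-Alkylation of the 4-hydroxy-2-pyranone anion; with dimethyl sulfate and a carbonate base the 4-oxygen should react in preference to the lactone carbonyl oxygen, giving the 4-methoxy-2-pyranone and not the 2-methoxy-4-pyranone isomer.

Step 11
Reactants: 15 1-tert-butyl 2-methyl (1S,2R,3S,4R)-3,4-bis(4-methoxy-3-methyl-2-oxo-2H-pyran-6-yl)-3,4-dimethylcyclobutane-1,2-dicarboxylate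
Product: 16 (1S,2R,3S,4R)-2-(methoxycarbonyl)-3,4-bis(4-methoxy-3-methyl-2-oxo-2H-pyran-6-yl)-3,4-dimethylcyclobutane-1-carboxylic acid
Conditions: CF3CO2H/CH2Cl2 (1:4), 0 °C → rt
Reagents that add atoms: none
Why: Acidolysis of the tert-butyl ester with loss of isobutene; the methyl ester and the methoxypyranones are stable to anhydrous acid and no stereocentre is touched.

## Compound list

1 | maleic anhydride | O=C1OC(=O)C=C1 | starting material
2 | 2-butyne | CC#CC | starting material
3 | cis-3,4-dimethylcyclobut-3-ene-1,2-dicarboxylic anhydride (meso) | CC1=C(C)[C@@H]2[C@H]1C(=O)OC2=O | intermediate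
4 | vinylene carbonate | O=C1OC=CO1 | starting material
5 | cis,anti,cis-1,4-dimethylbicyclo[2.2.0]hexane-2,3-diol cyclic carbonate 5,6-dicarboxylic anhydride (meso; carbonate ring trans to the anhydride carbonyls across the central cyclobutane, bridgehead methyls cis to them, carbonate exo) | O=C1O[C@@H]2[C@H](O1)[C@]3(C)[C@@]2(C)[C@H]4C(=O)OC(=O)[C@@H]34 | intermediate
6 | monomethyl ester of the 1,4-dimethylbicyclo[2.2.0]hexane-2,3-diol carbonate 5,6-dicarboxylic acid (single enantiomer; CO2Me on future C1, CO2H on future C2) | O=C1O[C@@H]2[C@H](O1)[C@]3(C)[C@@]2(C)[C@@H](C(=O)O)[C@H]3C(=O)OC | intermediate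
7 | tert-butyl methyl diester of the same carbonate diacid (CO2Me on future C1, CO2t-Bu on future C2) | O=C1O[C@@H]2[C@H](O1)[C@]3(C)[C@@]2(C)[C@@H](C(=O)OC(C)(C)C)[C@H]3C(=O)OC | intermediate
8 | tert-butyl methyl cis-2,3-dihydroxy-1,4-dimethylbicyclo[2.2.0]hexane-5,6-dicarboxylate (ester positions as in 7) | O[C@@H]1[C@H](O)[C@]2(C)[C@@]1(C)[C@@H](C(=O)OC(C)(C)C)[C@H]2C(=O)OC | intermediate
9 | 1-tert-butyl 2-methyl (1S,2R,3S,4R)-3,4-diformyl-3,4-dimethylcyclobutane-1,2-dicarboxylate | COC(=O)[C@@H]1[C@H](C(=O)OC(C)(C)C)[C@@](C)(C=O)[C@@]1(C)C=O | intermediate
10 | methyl 2-methylacetoacetate (methyl 2-methyl-3-oxobutanoate) | CC(=O)C(C)C(=O)OC | starting material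
11 | dilithium dienolate of methyl 2-methylacetoacetate | [Li+].[Li+].C=C([O-])C(C)=C([O-])OC | intermediate
12 | 1-tert-butyl 2-methyl (1S,2R,3S,4R)-3,4-bis(1-hydroxy-5-methoxy-4-methyl-3,5-dioxopentyl)-3,4-dimethylcyclobutane-1,2-dicarboxylate (mixture at the four side-chain centres) | COC(=O)[C@@H]1[C@H](C(=O)OC(C)(C)C)[C@@](C)(C(O)CC(=O)C(C)C(=O)OC)[C@@]1(C)C(O)CC(=O)C(C)C(=O)OC | intermediate
13 | 1-tert-butyl 2-methyl (1S,2R,3S,4R)-3,4-bis(5-methoxy-4-methyl-3,5-dioxopentanoyl)-3,4-dimethylcyclobutane-1,2-dicarboxylate | COC(=O)[C@@H]1[C@H](C(=O)OC(C)(C)C)[C@@](C)(C(=O)CC(=O)C(C)C(=O)OC)[C@@]1(C)C(=O)CC(=O)C(C)C(=O)OC | intermediate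
14 | 1-tert-butyl 2-methyl (1S,2R,3S,4R)-3,4-bis(4-hydroxy-3-methyl-2-oxo-2H-pyran-6-yl)-3,4-dimethylcyclobutane-1,2-dicarboxylate | COC(=O)[C@@H]1[C@H](C(=O)OC(C)(C)C)[C@@](C)(c2cc(O)c(C)c(=O)o2)[C@@]1(C)c1cc(O)c(C)c(=O)o1 | intermediate
15 | 1-tert-butyl 2-methyl (1S,2R,3S,4R)-3,4-bis(4-methoxy-3-methyl-2-oxo-2H-pyran-6-yl)-3,4-dimethylcyclobutane-1,2-dicarboxylate | COC(=O)[C@@H]1[C@H](C(=O)OC(C)(C)C)[C@@](C)(c2cc(OC)c(C)c(=O)o2)[C@@]1(C)c1cc(OC)c(C)c(=O)o1 | intermediate
16 | (1S,2R,3S,4R)-2-(methoxycarbonyl)-3,4-bis(4-methoxy-3-methyl-2-oxo-2H-pyran-6-yl)-3,4-dimethylcyclobutane-1-carboxylic acid (CNP0481603.1) | COC(=O)[C@@H]1[C@H](C(=O)O)[C@@](C)(c2cc(OC)c(C)c(=O)o2)[C@@]1(C)c1cc(OC)c(C)c(=O)o1 | target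

## Step count and risks

Total: 11 steps. Longest linear sequence: 11 steps (1 to 16); 10 enters at step 7.

**Step 2 (key step).**
- Risk: vinylene carbonate may be consumed by self-dimerisation and by oxetane formation with acetone faster than it adds across the hindered tetrasubstituted alkene. The biradical, which must close to a vicinal quaternary pair inside a strained bicycle, may revert or disproportionate by hydrogen transfer from a methyl group. Some attack on the anhydride face is also conceivable.
- Fallback (sets out from 3, returns at 9): sensitised addition of a second molecule of 1 to 3 (hν, acetophenone, MeCN) should give the cis,anti,cis bis-anhydride F1. The triplet of 1 is the partner best documented to add to cyclobutenes. Quinidine-mediated methanolysis with one equivalent of methanol opens one of the two equivalent anhydride rings to the hemiester F2. tert-Butyl trichloroacetimidate then gives the mixed diester anhydride F3. Water and pyridine in THF hydrolyse the remaining anhydride to the vicinal diacid F4. Oxidative bis-decarboxylation with Pb(OAc)4 (pyridine, 45 °C) gives the bicyclo[2.2.0]hex-2-ene F5. Ozonolysis with Me2S work-up cuts the sacrificial ring to 9.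

**Step 3.**
- Risk: discrimination between the two anhydride carbonyls may be weak or reversed, because the cis methyl groups on the neighbouring quaternary carbons crowd both carbonyls in a way the standard substrates do not. Conversion may also be slow at −55 °C through poor solubility.
- Fallback (sets out from 5, returns at 6): unselective opening (MeOH, Et3N, CH2Cl2, rt) gives 6 together with its mirror image, the hemiester ent-6 F6. Crystallisation of the diastereomeric 1-phenylethylammonium salt F7 and acidification returns 6. The amine enantiomer is chosen so that the salt of 6 is the less soluble.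

**Step 7.**
- Risk: after the first addition the lithium alkoxide can close onto the neighbouring cis formyl group as a five-membered lactolate, so the second addition stalls. Excess dianion may also deprotonate α to the ring esters and epimerise C1 or C2.
- Fallback (sets out from 9, returns at 12): 10 is silylated to the mono silyl enol ether F8 (Me3SiCl, Et3N) and then to the bis(trimethylsilyl) dienol ether F9 (LiN(i-Pr)2, Me3SiCl). A vinylogous Mukaiyama aldol addition of F9 to 9 (BF3·OEt2, CH2Cl2, −78 °C) keeps each aldolate capped on boron or silicon, not free as an alkoxide. Mild acidic work-up gives 12.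

**Step 9.**
- Risk: the two enolised diketone chains sit cis on adjacent carbons as a 1,4-diketone array, so an intramolecular aldol between a chain methylene and the ring-bound ketone of the other chain (cyclopentenone annulation) may compete with O-acylation. Longer exposure to base may also epimerise C1/C2.
- Fallback (sets out from 9, returns at 14): the lithium dienolate of 2,2,5,6-tetramethyl-4H-1,3-dioxin-4-one F10 (LiN(i-Pr)2, THF, −78 °C) adds to 9 to give the bis(hydroxy dioxinone) F11. Dess–Martin oxidation gives the bis(keto dioxinone) F12. Heating in toluene (110 °C) expels acetone, and each acylketene is captured by the enol of its own ketone, closing both hydroxypyranones of 14 without base.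

## Further compounds

F1 | step 2 | cis,anti,cis-1,4-dimethylbicyclo[2.2.0]hexane-2,3,5,6-tetracarboxylic 2,3:5,6-dianhydride | O=C1OC(=O)[C@@H]2[C@H]1[C@]3(C)[C@@]2(C)[C@H]4C(=O)OC(=O)[C@@H]34
F2 | step 2 | hemiester from opening one anhydride of F1 with methanol (CO2Me on future C1, CO2H on future C2) | O=C1OC(=O)[C@@H]2[C@H]1[C@]3(C)[C@@]2(C)[C@@H](C(=O)O)[C@H]3C(=O)OC
F3 | step 2 | tert-butyl methyl diester of F2 with the second anhydride intact | O=C1OC(=O)[C@@H]2[C@H]1[C@]3(C)[C@@]2(C)[C@@H](C(=O)OC(C)(C)C)[C@H]3C(=O)OC
F4 | step 2 | 5-(tert-butoxycarbonyl)-6-(methoxycarbonyl)-1,4-dimethylbicyclo[2.2.0]hexane-2,3-dicarboxylic acid | OC(=O)[C@@H]1[C@H](C(=O)O)[C@]2(C)[C@@]1(C)[C@@H](C(=O)OC(C)(C)C)[C@H]2C(=O)OC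
F5 | step 2 | tert-butyl methyl 1,4-dimethylbicyclo[2.2.0]hex-5-ene-2,3-dicarboxylate | C1=C[C@]2(C)[C@@]1(C)[C@@H](C(=O)OC(C)(C)C)[C@H]2C(=O)OC
F6 | step 3 | ent-6, mirror-image hemiester formed beside 6 in the unselective opening | O=C1O[C@H]2[C@@H](O1)[C@@]3(C)[C@]2(C)[C@H](C(=O)O)[C@@H]3C(=O)OC
F7 | step 3 | 1-phenylethylammonium salt of 6 (configuration of the amine not encoded in the SMILES) | O=C1O[C@@H]2[C@H](O1)[C@]3(C)[C@@]2(C)[C@@H](C(=O)[O-])[C@H]3C(=O)OC.CC([NH3+])c1ccccc1
F8 | step 7 | methyl 2-methyl-3-(trimethylsilyloxy)but-2-enoate | COC(=O)C(C)=C(C)O[Si](C)(C)C
F9 | step 7 | 1-methoxy-2-methyl-1,3-bis(trimethylsilyloxy)buta-1,3-diene | COC(O[Si](C)(C)C)=C(C)C(=C)O[Si](C)(C)C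
F10 | step 9 | 2,2,5,6-tetramethyl-4H-1,3-dioxin-4-one | CC1=C(C)C(=O)OC(C)(C)O1
F11 | step 9 | 1-tert-butyl 2-methyl 3,4-bis[1-hydroxy-2-(2,2,5-trimethyl-4-oxo-4H-1,3-dioxin-6-yl)ethyl]-3,4-dimethylcyclobutane-1,2-dicarboxylate | COC(=O)[C@@H]1[C@H](C(=O)OC(C)(C)C)[C@@](C)(C(O)CC2=C(C)C(=O)OC(C)(C)O2)[C@@]1(C)C(O)CC1=C(C)C(=O)OC(C)(C)O1
F12 | step 9 | 1-tert-butyl 2-methyl 3,4-bis[(2,2,5-trimethyl-4-oxo-4H-1,3-dioxin-6-yl)acetyl]-3,4-dimethylcyclobutane-1,2-dicarboxylate | COC(=O)[C@@H]1[C@H](C(=O)OC(C)(C)C)[C@@](C)(C(=O)CC2=C(C)C(=O)OC(C)(C)O2)[C@@]1(C)C(=O)CC1=C(C)C(=O)OC(C)(C)O1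
A1 | alternative 1 | meso di-tert-butyl 3,4-bis(5-methoxy-4-methyl-3,5-dioxopentanoyl)-3,4-dimethylcyclobutane-1,2-dicarboxylate | CC(C)(C)OC(=O)[C@@H]1[C@H](C(=O)OC(C)(C)C)[C@@](C)(C(=O)CC(=O)C(C)C(=O)OC)[C@@]1(C)C(=O)CC(=O)C(C)C(=O)OC
A2 | alternative 1 | meso di-tert-butyl 3,4-bis(chlorocarbonyl)-3,4-dimethylcyclobutane-1,2-dicarboxylate | CC(C)(C)OC(=O)[C@@H]1[C@H](C(=O)OC(C)(C)C)[C@@](C)(C(Cl)=O)[C@@]1(C)C(Cl)=O
A3 | alternative 1 | 1-methoxy-2-methyl-1,3-bis(trimethylsilyloxy)buta-1,3-diene | COC(O[Si](C)(C)C)=C(C)C(=C)O[Si](C)(C)C
A4 | alternative 2 | meso dimethyl 3,4-bis(4-hydroxy-3-methyl-2-oxo-2H-pyran-6-yl)-3,4-dimethylcyclobutane-1,2-dicarboxylate | COC(=O)[C@@H]1[C@H](C(=O)OC)[C@@](C)(c2cc(O)c(C)c(=O)o2)[C@@]1(C)c1cc(O)c(C)c(=O)o1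
A5 | alternative 2 | meso dimethyl 3,4-bis(5-tert-butoxy-4-methyl-3,5-dioxopent-1-yn-1-yl)-3,4-dimethylcyclobutane-1,2-dicarboxylate | COC(=O)[C@@H]1[C@H](C(=O)OC)[C@@](C)(C#CC(=O)C(C)C(=O)OC(C)(C)C)[C@@]1(C)C#CC(=O)C(C)C(=O)OC(C)(C)C
A6 | alternative 3 | cis,anti,cis-2,3-dimethylbicyclo[2.2.0]hex-5-ene-2,3-dicarboxylic anhydride | C1=C[C@H]2[C@@H]1[C@]3(C)C(=O)OC(=O)[C@]23C
A7 | alternative 3 | cis-1,2-dimethyl-1,2-dihydrophthalic anhydride | C[C@]12C=CC=C[C@@]1(C)C(=O)OC2=O
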